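The meeting opened on slowness: the chair noted that the delta run still crawls at its end, and asked what adding target to the same charge does to it.

in all of them: starting material 0.250 M
- delta: reagent 0.625 M; free catalyst 0.0130 M
- epsilon: reagent 1.90 M; free catalyst 0.0130 M
- beta: reagent 0.625 M; free catalyst 0.0390 M
- theta: reagent 0.625 M; free catalyst 0.0130 M; target 0.120 M; time 71 min

- delta run (time / min: [starting material] / M): 2.8: 0.2238; 4.5: 0.2115; 7.1: 0.1906; 11: 0.1612; 18: 0.1224; 28: 0.0855; 45: 0.0509; 71: 0.0258
- epsilon run (time / min: [starting material] / M): 2.8: 0.2143; 4.5: 0.1917; 7.1: 0.1643; 11: 0.1330; 18: 0.0948; 28: 0.0609; 45: 0.0318; 71: 0.0172
- beta run (time / min: [starting material] / M): 2.8: 0.1972; 4.5: 0.1673; 7.1: 0.1305; 11: 0.0883; 18: 0.0465; 28: 0.0212; 45: 0.0051; 71: 0.0024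

(scatter of a reading: 0.001 M)

- how the opening rate goes with [free catalyst] round the charge of the delta run: the exponent of the rate at two percent of starting material gone to target
- how the opening rate goes with [reagent] round the charge of the delta run: the exponent of the rate at two percent of starting material gone to target
- starting material in the theta run at 71 min, as a share of the starting material charged

- Overall: starting material + reagent -> target, with free catalyst as catalyst.
- Constant volume, constant temperature.
- What is held in complexes is read along with the free species.
- "The second partner" is reagent.
- An order is taken over about fifteen percent of the charge, up and down.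

The analyst proposed reckoning theta as delta plus a correction for the 0.120 M of added target. Delta's reading gives the large term, a share of 10.3% at 71 min.

To bound the correction, she defined the tail constant k_t, the pseudo-first-order constant of delta's last interval, ln(S before/S after) over the minutes between, with S the starting material. From delta's readings, 0.0261 min⁻¹.

A colleague tried k_t on the epsilon run, at 1.90 M of reagent. Carried across its last interval, it turns 0.0318 M into 0.01612 M, and epsilon reads 0.0172 M, with a scatter of 0.001 M. So, as read, the tail pace differed little between the delta and epsilon runs.

The analyst then tried a trial case, an estimate and not a bound: k_t held over theta's whole 71 min gives a share of 15.6%, which stands 5.3 percentage points above delta's reading.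

The chair asked whether target is the brake at all. Over the first 7.1 min, the beta run's mean constant stood 2.40 times delta's. Beta's interval from 18 min to 28 min covers nearly the same starting material as delta's last interval, yet its constant stands 3.01 times k_t, a ratio larger than the opening one. The meeting read this as a brake that follows minutes more than target, took the correction as close to nothing, and committed to about 10.3% for theta.

The forecast, with order 0.82 in free catalyst, order 0.47 in reagent and a theta share of 13.3%, differs from this reckoning on theta, invoking “inhibition involving product and reagent”.

The flask gives order 0.90 in free catalyst, order 0.62 in reagent and a theta share of 10.6%.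

    free catalyst + starting material ⇌ catalyst-substrate complex (5.694 M⁻¹ min⁻¹, 0.3270 min⁻¹)
    catalyst-substrate complex + reagent → target + free catalyst (1.644 M⁻¹ min⁻¹)
    free catalyst → spent catalyst (0.04020 min⁻¹)
    starting material → decomposed substrate (0.01530 min⁻¹)

Theta's mean constant over 71 min is 0.0316 min⁻¹, faster than k_t, so theta did not run at the tail pace from the start. Theta also shows where part of the starting material went. With the path to decomposed substrate taken away, its share at 71 min rises from 10.6% to 33.6%. That path thus costs theta 23 points, which is 26% of what is missing.

All runs come from a simulation with made-up constants, and the scatter is random.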